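G is the solid, J its dissolved form, and Z the partner suspected of binding J into L while itself decaying to X. Follow one dissolved unit: it stands at a fork, J or L, and you can carry its binding odds, L divided by J, from run to run.

the same everywhere: G 13 mM

| charge | Z | remark | time |
|---|---|---|---|
| south | 13 mM | run made earlier |  |
| north | 29 mM | run made earlier |  |
| flask | 19.5 mM |  | 8.0 h |

| run | time / h | L / % | J / % |
|---|---|---|---|
| south | 1.50 | 11 | 42 |
| south | 3.00 | 10 | 59 |
| south | 5.00 | 7 | 72 |
| south | 6.00 | 8 | 73 |
| north | 0.500 | 5 | 9 |
| north | 1.33 | 17 | 30 |
| north | 3.00 | 22 | 54 |
| north | 6.00 | 14 | 69 |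

(scatter of a reading: 2 percentage points)

- how much L there is at 8.0 h, in percent of the G charged
- concentration of J in solution at 8.0 h, in percent of saturation

- G is a solid; its amount is given per volume of the solution
- the earlier runs were read with a standard deviation of 2 percentage points
- on the list of suspects stand: Z -> X; J + Z <-> L; G <-> J; L <-> Q
- at the start none of G is in solution
- J means what is dissolved; the solid is not counted in it

1. Turn the Z charge. By hand, the odds follow Z, and north holds 2.23 times the Z of south. At 3.00 h the readings give 0.407 against 0.169, a ratio of 2.40. Your flask is charged with 0.672 of the Z charge of north.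

2. Turn the time. By hand, the odds fall as Z is lost. In north the readings go from 0.407 to 0.203 by 6.00 h, which reads as a halving time of 2.98 h, with the scatter of those readings in it. I read north: its last L, 14%, stands higher above the scatter of 2 percentage points than the last L of south, 8%.

3. Scale the north reading by both settings. My estimate of the binding odds of your flask at 8.0 h, L over J, comes to 0.0857.

4. Take J for your flask from the last south reading, 73%; the reading before it is 72%, and the scatter is 2 points. My reckoning gives 6.26% of L, and, if I take that reading level for saturation, J close to saturation.

The forecast, holding that the binding “sits close to equilibrium”, says 6% of L (4% to 8.5%) and 94% of saturation (78% to 100%), against my 6.26%.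

The flask gives 6.29% of L and J at 103% of saturation, with odds of 0.0847.

    Z → X (k = 0.363 /h)
    J + Z ⇌ L (K = 52.0 /M, k = 80.1 /M/h)
    G ⇌ J, rate k3*(cs3 - [J]) while solid is left; crystals form when [J] > cs3 (solubility = 9.40 mM, k = 0.660 /h)
    L ⇌ Q (K = 7.50, k = 0.0285 /h)

In this flask at 8.00 h, the binding step by itself relaxes with a half-life of 0.286 h, both ways together, which is shorter than the time 8.0 h: a rapid equilibrium. Now carry the odds to the neighbouring flask, the same charge read at 20 h. With the halving time 2.98 h read from north, they fall to 0.00527, and on its J of 72.5% that means 0.382% of L. The neighbour holds 0.366% of L, with free Z at 0.42% of its charge.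

(The numbers in the tables come from a simulation for an exercise; scatter was added.)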